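**Retrosynthetic overview**

- The strategy rests on the free secondary amine N5 of the 24-membered ring. N5 lies between C4 of the three-carbon arm (ending at amide N1 on the ring B propenoyl group) and C6 of the four-carbon arm (ending at amide N10 on the ring A propenoyl group). The N5–C4 bond is therefore cut last, back to a primary amine and an aldehyde, and N5 never needs a protecting group.
- The aryl sulfate on ring A is carried as its neopentyl diester, which should survive CF3CO2H and hydride and is cleaved at the end with azide.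
- The open-chain amino aldehyde is stored as a Boc carbamate and a diethyl acetal. Its ring A propenamide comes from a Heck coupling of an aryl bromide with the acrylamide of N-Boc-1,4-diaminobutane. Its ring B propenamide comes from a Doebner condensation followed by amidation with 3,3-diethoxypropan-1-amine.
- The diaryl ether is made first by SNAr of 5-bromo-2-methoxyphenol on 4-fluorobenzaldehyde. The bromine (para to the masked phenol, meta to the ether oxygen) fixes the 1,3,4-pattern of ring A without a regioselective halogenation.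
- Rings A and B are bought in; the only ring formed is the macrocycle, closed in step 8.

Key step: step 8

Remark: neopentyl chlorosulfate is taken as a purchased reagent (otherwise one operation from neopentyl alcohol and SO2Cl2), and the target is expected as the inner salt (N5 ammonium, aryl sulfate), which the neutral SMILES represents.

**Route**

Step 1
Reactants: 1 5-bromo-2-methoxyphenol; 2 4-fluorobenzaldehyde
Product: 3 4-(5-bromo-2-methoxyphenoxy)benzaldehyde
Conditions: K2CO3, DMF, 110 °C
Reagents that add atoms: none
Why: Nucleophilic aromatic substitution (SNAr): the para-formyl group activates the fluoride toward the phenoxide, and the bromine already sits where the ring A side chain is needed.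

Step 2
Reactants: 3 4-(5-bromo-2-methoxyphenoxy)benzaldehyde; 4 malonic acid
Product: 6 (E)-3-[4-(5-bromo-2-methoxyphenoxy)phenyl]prop-2-enoic acid, via arylidenemalonic acid 5 (not isolated)
Conditions: pyridine, piperidine (cat.), 100 °C; then aq. HCl
Reagents that add atoms: none
Why: Knoevenagel–Doebner condensation: the arylidenemalonic acid decarboxylates in hot pyridine and should give the E-propenoic acid under thermodynamic control.

Step 3
Reactants: 6 (E)-3-[4-(5-bromo-2-methoxyphenoxy)phenyl]prop-2-enoic acid
Product: 7 (E)-3-[4-(5-bromo-2-hydroxyphenoxy)phenyl]prop-2-enoic acid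
Conditions: BBr3 (3 equiv), CH2Cl2, −78 → 0 °C; then H2O
Reagents that add atoms: none
Why: Lewis acid O-demethylation of an aryl methyl ether (bromide attacks the methyl group of the boron-complexed ether); the diaryl ether, the aryl bromide and the E-propenoic acid should be inert at low temperature.

Step 4
Reactants: 7 (E)-3-[4-(5-bromo-2-hydroxyphenoxy)phenyl]prop-2-enoic acid; 8 3,3-diethoxypropan-1-amine
Product: 9 (E)-3-[4-(5-bromo-2-hydroxyphenoxy)phenyl]-N-(3,3-diethoxypropyl)prop-2-enamide
Conditions: EDC·HCl, HOBt (cat.), DMF, 0 °C → rt; aq. NaHCO3 work-up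
Reagents that add atoms: none
Why: Carbodiimide/HOBt amide coupling: the primary amine outcompetes the hindered phenol for the active ester, and the non-acidic medium leaves the diethyl acetal intact.

Step 5
Reactants: 10 tert-butyl N-(4-aminobutyl)carbamate (N-Boc-1,4-diaminobutane); 11 prop-2-enoyl chloride (acryloyl chloride)
Product: 12 tert-butyl N-[4-(prop-2-enoylamino)butyl]carbamate
Conditions: Et3N, CH2Cl2, 0 °C
Reagents that add atoms: none
Why: N-acylation of the free primary amine with an acid chloride at low temperature; the carbamate nitrogen does not react.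

Step 6
Reactants: 9 (E)-3-[4-(5-bromo-2-hydroxyphenoxy)phenyl]-N-(3,3-diethoxypropyl)prop-2-enamide; 12 tert-butyl N-[4-(prop-2-enoylamino)butyl]carbamate
Product: 13 tert-butyl N-[4-[[(E)-3-[3-[4-[(E)-3-(3,3-diethoxypropylamino)-3-oxoprop-1-enyl]phenoxy]-4-hydroxyphenyl]prop-2-enoyl]amino]butyl]carbamate
Conditions: Pd(OAc)2 (5 mol %), P(o-tol)3 (15 mol %), Et3N, DMF, 100 °C
Reagents that add atoms: none
Why: Mizoroki–Heck reaction: zerovalent palladium formed in situ inserts into the C–Br bond, and syn carbopalladation of the terminal acrylamide followed by syn β-hydride elimination should give the E alkene; the 1,2-disubstituted propenamide on ring B is far less reactive than the terminal alkene, and para-bromophenols are established substrates under these conditions.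

Step 7
Reactants: 13 tert-butyl N-[4-[[(E)-3-[3-[4-[(E)-3-(3,3-diethoxypropylamino)-3-oxoprop-1-enyl]phenoxy]-4-hydroxyphenyl]prop-2-enoyl]amino]butyl]carbamate
Product: 14 tert-butyl N-[4-[[(E)-3-[3-[4-[(E)-3-(3,3-diethoxypropylamino)-3-oxoprop-1-enyl]phenoxy]-4-(2,2-dimethylpropoxysulfonyloxy)phenyl]prop-2-enoyl]amino]butyl]carbamate
Conditions: NaN(SiMe3)2 (1.0 equiv), THF, −78 °C; then neopentyl chlorosulfate, −78 → 0 °C
Reagents that add atoms: neopentyl chlorosulfate, CC(C)(C)COS(=O)(=O)Cl
Why: O-sulfonylation of a phenoxide with an alkyl chlorosulfate (protected sulfate monoester synthesis): one equivalent of base should deprotonate only the phenol, which is far more acidic than the amide and carbamate N–H groups.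

Step 8
Reactants: 14 tert-butyl N-[4-[[(E)-3-[3-[4-[(E)-3-(3,3-diethoxypropylamino)-3-oxoprop-1-enyl]phenoxy]-4-(2,2-dimethylpropoxysulfonyloxy)phenyl]prop-2-enoyl]amino]butyl]carbamate
Product: 17 macrocyclic secondary amine carrying the neopentyl sulfate diester (24-membered ring; N5–H free; both propenamide C=C bonds E), via amino aldehyde 15 (not isolated), via macrocyclic imine 16 (not isolated)
Conditions: CF3CO2H/H2O 9:1, CH2Cl2, 0 °C → rt; evaporate; then slow addition (in MeCN) to NaBH(OAc)3, i-Pr2NEt, AcOH, ClCH2CH2Cl, rt, about 1 mM final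
Reagents that add atoms: none
Why: Aqueous CF3CO2H removes the Boc group and hydrolyses the diethyl acetal; once the ammonium salt of 15 is neutralised at about 1 mM, the primary amine adds to the aldehyde carbon C4 and loses water, and NaBH(OAc)3 reduces the resulting macrocyclic iminium ion 16 to the secondary amine N5, which creates the N5–C4 bond. The closest known reaction type is the macrocyclising reductive amination of amino aldehydes with NaBH(OAc)3 under high dilution. The 24-membered ring closes in a 24-exo-trig attack of nitrogen on the aldehyde carbonyl, and because imine formation is reversible, open-chain oligomeric imines can fall back to monomer and drain into the ring before hydride fixes them. No stereocenter is formed and both E alkenes stay as they are. The step needs the amine to choose the aldehyde over the two propenamide acceptors, iminium reduction to outrun aldehyde reduction, and N5 not to be alkylated twice: the aldehyde is by far the strongest electrophile present, NaBH(OAc)3 reduces iminium ions much faster than aldehydes, and slow addition keeps the unreacted amino aldehyde scarce. The aldehyde is placed on the three-carbon arm because amide N1 would have to form a four-membered ring to trap it (on the four-carbon arm a five-membered N-acyl hemiaminal would form), and the neopentyl sulfate diester is inert to CF3CO2H and to the borohydride.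

Step 9
Reactants: 17 macrocyclic secondary amine carrying the neopentyl sulfate diester
Product: 18 CID124202369 (24-membered bis-lactam with ring A aryl hydrogen sulfate and free N5; both C=C bonds E; expected as the inner salt)
Conditions: NaN3, DMF, 65 °C; then AcOH to pH 5; reverse-phase chromatography
Reagents that add atoms: none
Why: SN2 dealkylation of the sulfate diester: azide attacks the neopentyl CH2 and the aryl sulfate monoanion leaves, the standard removal of a neopentyl sulfate protecting group; the propenamides and the secondary amine should be inert to azide.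

**Compound list**

1 | 5-bromo-2-methoxyphenol | COc1ccc(Br)cc1O | starting material
2 | 4-fluorobenzaldehyde | O=Cc1ccc(F)cc1 | starting material
3 | 4-(5-bromo-2-methoxyphenoxy)benzaldehyde | COc1ccc(Br)cc1Oc1ccc(C=O)cc1 | intermediate
4 | malonic acid | OC(=O)CC(=O)O | starting material
5 | 2-[[4-(5-bromo-2-methoxyphenoxy)phenyl]methylidene]propanedioic acid (not isolated) | COc1ccc(Br)cc1Oc1ccc(C=C(C(=O)O)C(=O)O)cc1 | intermediate
6 | (E)-3-[4-(5-bromo-2-methoxyphenoxy)phenyl]prop-2-enoic acid | COc1ccc(Br)cc1Oc1ccc(/C=C/C(=O)O)cc1 | intermediate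
7 | (E)-3-[4-(5-bromo-2-hydroxyphenoxy)phenyl]prop-2-enoic acid | OC(=O)/C=C/c1ccc(Oc2cc(Br)ccc2O)cc1 | intermediate
8 | 3,3-diethoxypropan-1-amine | CCOC(CCN)OCC | starting material
9 | (E)-3-[4-(5-bromo-2-hydroxyphenoxy)phenyl]-N-(3,3-diethoxypropyl)prop-2-enamide | CCOC(CCNC(=O)/C=C/c1ccc(Oc2cc(Br)ccc2O)cc1)OCC | intermediate
10 | tert-butyl N-(4-aminobutyl)carbamate | NCCCCNC(=O)OC(C)(C)C | starting material
11 | prop-2-enoyl chloride | C=CC(=O)Cl | starting material
12 | tert-butyl N-[4-(prop-2-enoylamino)butyl]carbamate | C=CC(=O)NCCCCNC(=O)OC(C)(C)C | intermediate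
13 | tert-butyl N-[4-[[(E)-3-[3-[4-[(E)-3-(3,3-diethoxypropylamino)-3-oxoprop-1-enyl]phenoxy]-4-hydroxyphenyl]prop-2-enoyl]amino]butyl]carbamate | CCOC(CCNC(=O)/C=C/c1ccc(Oc2cc(/C=C/C(=O)NCCCCNC(=O)OC(C)(C)C)ccc2O)cc1)OCC | intermediate
14 | tert-butyl N-[4-[[(E)-3-[3-[4-[(E)-3-(3,3-diethoxypropylamino)-3-oxoprop-1-enyl]phenoxy]-4-(2,2-dimethylpropoxysulfonyloxy)phenyl]prop-2-enoyl]amino]butyl]carbamate | CCOC(CCNC(=O)/C=C/c1ccc(Oc2cc(/C=C/C(=O)NCCCCNC(=O)OC(C)(C)C)ccc2OS(=O)(=O)OCC(C)(C)C)cc1)OCC | intermediate
15 | (E)-N-(4-aminobutyl)-3-[4-(2,2-dimethylpropoxysulfonyloxy)-3-[4-[(E)-3-oxo-3-(3-oxopropylamino)prop-1-enyl]phenoxy]phenyl]prop-2-enamide (formed as its trifluoroacetate salt; not isolated) | NCCCCNC(=O)/C=C/c1ccc(OS(=O)(=O)OCC(C)(C)C)c(Oc2ccc(/C=C/C(=O)NCCC=O)cc2)c1 | intermediate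
16 | macrocyclic imine with C4=N5 double bond, neopentyl sulfate diester on ring A, both propenamide C=C bonds E (reduced as its iminium ion; not isolated) | O=C1/C=C/c2ccc(OS(=O)(=O)OCC(C)(C)C)c(c2)Oc2ccc(cc2)/C=C/C(=O)NCCC=NCCCCN1 | intermediate
17 | 24-membered macrocycle with free secondary amine N5 and neopentyl sulfate diester on ring A, both propenamide C=C bonds E | O=C1/C=C/c2ccc(OS(=O)(=O)OCC(C)(C)C)c(c2)Oc2ccc(cc2)/C=C/C(=O)NCCCNCCCCN1 | intermediate
18 | CID124202369, 24-membered macrocycle with free N5 and aryl hydrogen sulfate on ring A, both propenamide C=C bonds E | O=C1/C=C/c2ccc(OS(=O)(=O)O)c(c2)Oc2ccc(cc2)/C=C/C(=O)NCCCNCCCCN1 | target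

**Step count**

Total: 9 steps. Longest linear sequence: 8 steps (steps 1, 2, 3, 4, 6, 7, 8 and 9, from 5-bromo-2-methoxyphenol); step 5 is a one-step side branch.

**Steps most likely to fail**

Step 8 (macrocyclising reductive amination). Imine formation between two molecules may outpace ring closure, so that hydride fixes linear and cyclic dimers. The new secondary amine may take up a second aldehyde, and direct reduction of the aldehyde may drain material.

The fallback closes the same C4–N5 bond by an intramolecular Staudinger/aza-Wittig reaction, with no free amine and no hydride present during ring closure. It sets out from 9 and comes back to the route at 16.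
- 9 is coupled with acrylic acid (Pd(OAc)2, P(o-tol)3, Et3N, DMF, 100 °C) to give (E)-3-[3-[4-[(E)-3-(3,3-diethoxypropylamino)-3-oxoprop-1-enyl]phenoxy]-4-hydroxyphenyl]prop-2-enoic acid F1.
- Amidation with commercial 4-azidobutan-1-amine (EDC·HCl, HOBt, DMF) gives the azido amide F2.
- Sulfation as in step 7 gives the azido neopentyl sulfate F3.
- Brief treatment with CF3CO2H/H2O in CH2Cl2 at 0 °C hydrolyses the acetal to the azido aldehyde F4.
- Slow addition of F4 to PPh3 in toluene at 80 °C (about 1 mM) converts the azide into the iminophosphorane F5, which should close onto the aldehyde to give the macrocyclic imine 16.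
- NaBH(OAc)3/AcOH then reduces 16 to 17.

Step 6 (Heck coupling on the free bromophenol). Oxidative addition into the electron-rich aryl bromide, present partly as phenoxide under Et3N, may be slow, so that thermal oligomerisation of acrylamide 12 and hydrodebromination overtake the coupling.

The fallback masks the phenol for the coupling. It sets out from 9 and comes back at 13.
- Ac2O/pyridine at 0 °C gives the aryl acetate F6, an ordinary non-phenoxide aryl bromide.
- Heck coupling with 12 under the step 6 conditions gives the coupled acetate F7.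
- K2CO3 in MeOH at 0 °C removes the acetyl group and returns 13.

Step 7 (sulfation of 13). The base or the chlorosulfate may engage the carbamate or amide N–H groups, or the sodium phenoxide of this large polar molecule may aggregate at −78 °C so that O-sulfonylation stalls.

The fallback installs the sulfate before the C–C coupling, when only one amide N–H is present. It sets out from 9 and comes back at 14.
- 9 with NaN(SiMe3)2 and neopentyl chlorosulfate (THF, −78 → 0 °C) gives the bromoaryl neopentyl sulfate F8.
- Heck coupling of F8 with 12 (Pd(OAc)2, P(o-tol)3, i-Pr2NEt, DMF, 90 °C; hindered base to spare the diester) gives 14 directly, without passing through 13.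

**Further compounds**

F1 | step 8 | (E)-3-[3-[4-[(E)-3-(3,3-diethoxypropylamino)-3-oxoprop-1-enyl]phenoxy]-4-hydroxyphenyl]prop-2-enoic acid | CCOC(CCNC(=O)/C=C/c1ccc(Oc2cc(/C=C/C(=O)O)ccc2O)cc1)OCC
F2 | step 8 | (E)-N-(4-azidobutyl)-3-[3-[4-[(E)-3-(3,3-diethoxypropylamino)-3-oxoprop-1-enyl]phenoxy]-4-hydroxyphenyl]prop-2-enamide | CCOC(CCNC(=O)/C=C/c1ccc(Oc2cc(/C=C/C(=O)NCCCCN=[N+]=[N-])ccc2O)cc1)OCC
F3 | step 8 | (E)-N-(4-azidobutyl)-3-[3-[4-[(E)-3-(3,3-diethoxypropylamino)-3-oxoprop-1-enyl]phenoxy]-4-(2,2-dimethylpropoxysulfonyloxy)phenyl]prop-2-enamide | CCOC(CCNC(=O)/C=C/c1ccc(Oc2cc(/C=C/C(=O)NCCCCN=[N+]=[N-])ccc2OS(=O)(=O)OCC(C)(C)C)cc1)OCC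
F4 | step 8 | (E)-N-(4-azidobutyl)-3-[4-(2,2-dimethylpropoxysulfonyloxy)-3-[4-[(E)-3-oxo-3-(3-oxopropylamino)prop-1-enyl]phenoxy]phenyl]prop-2-enamide | O=CCCNC(=O)/C=C/c1ccc(Oc2cc(/C=C/C(=O)NCCCCN=[N+]=[N-])ccc2OS(=O)(=O)OCC(C)(C)C)cc1
F5 | step 8 | iminophosphorane of F4 (N-triphenylphosphoranylidene in place of the azide) | O=CCCNC(=O)/C=C/c1ccc(Oc2cc(/C=C/C(=O)NCCCCN=P(c3ccccc3)(c3ccccc3)c3ccccc3)ccc2OS(=O)(=O)OCC(C)(C)C)cc1
F6 | step 6 | [4-bromo-2-[4-[(E)-3-(3,3-diethoxypropylamino)-3-oxoprop-1-enyl]phenoxy]phenyl] acetate | CCOC(CCNC(=O)/C=C/c1ccc(Oc2cc(Br)ccc2OC(C)=O)cc1)OCC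
F7 | step 6 | O-acetyl derivative of 13 (aryl acetate in place of the ring A phenol) | CCOC(CCNC(=O)/C=C/c1ccc(Oc2cc(/C=C/C(=O)NCCCCNC(=O)OC(C)(C)C)ccc2OC(C)=O)cc1)OCC
F8 | step 7 | [4-bromo-2-[4-[(E)-3-(3,3-diethoxypropylamino)-3-oxoprop-1-enyl]phenoxy]phenyl] 2,2-dimethylpropyl sulfate | CCOC(CCNC(=O)/C=C/c1ccc(Oc2cc(Br)ccc2OS(=O)(=O)OCC(C)(C)C)cc1)OCC
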